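All runs are calculated for substances that don't exist.

With a small charge of solid substrate, the question is what each equivalent of reagent buys, so keep a ledger on the reagent.

all flasks: solid substrate 0.094 M
- Sunday's: reagent 0.70 equiv; initiator 14 mol%; run made earlier
- Thursday's: reagent 0.70 equiv; initiator 22 mol%; run made earlier
- Friday's: reagent 1 equiv; initiator 10 mol%; run made earlier
- flask: reagent 0.700 equiv; initiator 10 mol%; time 8.0 d

- Sunday's (time / d: target / %): 1.25: 17.4; 2.08: 27.5; 3.00: 33.2; 6.00: 38.0; 10.0: 35.7
- Thursday's (time / d: target / %): 1.25: 16.2; 2.08: 24.8; 3.00: 33.1; 6.00: 40.6; 10.0: 40.9
- Friday's (time / d: target / %): 1.25: 19.5; 2.08: 30.2; 3.00: 38.3; 6.00: 47.4; 10.0: 47.3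

(scatter of a reading: 0.5 percentage points)

- percentages count the solid substrate that a species holds: one ended chains or side product counts as two
- solid, in amounts per volume of the solution: solid substrate
- reactions considered so far: solid substrate <-> starting material; starting material + initiating radical -> capped initiator + first chain carrier; 2 first chain carrier -> ended chains; initiator -> 2 initiating radical; starting material + target -> side product; starting material + second chain carrier -> by-product + first chain carrier; reagent + first chain carrier <-> target + second chain carrier
- at the start none of the solid substrate is in solution

* time, not beyond 8.0 d, at which the flask holds most target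
* the amount of target, in percent of the solid substrate charged, at that time
* the first time at which target reaches 11%, in the same percent, in d

By the listed steps, the exchange of reagent with first chain carrier runs both ways, so the ledger counts net: a target that falls back is reagent unspent again, and each mole of reagent spent net is one target, which stays or is taken by starting material into side product. The ledger therefore has three entries: reagent unspent, target, and half of the side product percentage, since one side product counts as two. Target tops out at the crossing where its making falls to the rate of its loss. In Sunday's run that top reads 38.0% at 6.00 d, with 35.7% at 10.0 d, each reading carrying a scatter of 0.5 percentage points.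

Sunday's run gives 0.543 for η, the reagent yield, meaning target at its highest reading per equivalent of reagent charged. My reckoning for this flask is η times 0.700 equiv, or 38.0%. I hold that as a high figure, since Thursday's run, with more initiator, reads a higher yield of 0.584, and this flask has less.

The forecast is lower than my figure: 36.5% (range 34% to 39%) at 5 d, and the asked level at 0.78 d, on the ground that “The chain dies earlier”.

    solid substrate ⇌ starting material, rate k1*(cs1 - [starting material]) while solid is left; crystals form when [starting material] > cs1 (solubility = 8.30 mM, k = 0.100 h⁻¹)
    starting material + initiating radical → capped initiator + first chain carrier (k = 2.10 × 10⁷ L mol⁻¹ h⁻¹)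
    2 first chain carrier → ended chains (k = 3.90 × 10⁶ L mol⁻¹ s⁻¹)
    initiator → 2 initiating radical (k = 0.00750 h⁻¹)
    starting material + target → side product (k = 1.80 L mol⁻¹ h⁻¹)
    starting material + second chain carrier → by-product + first chain carrier (k = 3.10 × 10⁶ L mol⁻¹ h⁻¹)
    reagent + first chain carrier ⇌ target + second chain carrier (K = 1.00, k = 8.50 × 10⁵ L mol⁻¹ h⁻¹)

The flask gives 36.5% at 4.68 d and reaches the asked level at 0.697 d, each inside the forecast's range. At that top it holds 24.4% of side product and 30.4% of the reagent's own charge, so 0.487 equiv spent stands against 48.7% in the other two entries. Its own η is 0.521.

For the neighbour flask with 0.280 equiv of reagent, Sunday's η gives 15.2%. The computed best there is 17.4%, with reagent the limiting reagent at 1.0% of its charge left. That lies below the forecast's low end, so a reagent charge cut that far would make the forecast wrong.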